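**Strategy.** Everything rests on disconnecting the 2,2-dimethyl-2H-pyran ring fused to the B ring (O1–C2–C3=C4–C4a–C8a) to a five-membered 2,2-dimethyl-2,3-dihydrobenzofuran whose C3 carries the future C4 as an exocyclic CH2OH. Triflation triggers a phenonium-type 1,2-aryl shift that enlarges the furan ring by one carbon and installs the C3=C4 alkene in the same operation. The step exploits the aryl carbon C3′, flanked by O2′ and O4′, as neighbouring group and the proton-free quaternary C2. The precursor comes from 2,4-dihydroxybenzaldehyde by chelation-controlled Claisen rearrangement and cyclisation. Homologation, Evans alkylation with a prenylated benzyl bromide and Mitsunobu closure then build the (3R)-isoflavan.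

Key step: step 4

Remark: the stereocentre of the target (C3 of the chroman) is R by CIP analysis of the given SMILES; (2E)-4-chloro-3-methylbut-2-en-1-yl acetate 2 (the C5 chloro-acetate of industrial vitamin A chemistry) is assumed to be purchased, and its alkene geometry is irrelevant because the [3,3] shift erases it.

**Route**

Step 1
Reactants: 1 2,4-dihydroxybenzaldehyde; 2 (2E)-4-chloro-3-methylbut-2-en-1-yl acetate
Product: 4 2-hydroxy-4-{[(2E)-4-hydroxy-2-methylbut-2-en-1-yl]oxy}benzaldehyde, via (2E)-4-(4-formyl-3-hydroxyphenoxy)-3-methylbut-2-en-1-yl acetate 3 (not isolated)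
Conditions: K2CO3, KI (cat.), acetone, reflux; then MeOH, rt
Reagents that add atoms: none
Why: Williamson etherification should occur only at the 4-OH because the 2-OH is tied up in a hydrogen bond to the formyl group, and the carbonate left in the flask then transesterifies the primary acetate in methanol.

Step 2
Reactants: 4 2-hydroxy-4-{[(2E)-4-hydroxy-2-methylbut-2-en-1-yl]oxy}benzaldehyde
Product: 6 rac-4-hydroxy-3-(hydroxymethyl)-2,2-dimethyl-2,3-dihydro-1-benzofuran-5-carbaldehyde, via rac-2,4-dihydroxy-3-(1-hydroxy-3-methylbut-3-en-2-yl)benzaldehyde 5 (not isolated)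
Conditions: 1,2-dichlorobenzene, 180 °C; then Amberlyst-15 (cat.), 60 °C
Reagents that add atoms: none
Why: the aromatic Claisen rearrangement should go to C3 (bond fixation by the chelated o-hydroxy aldehyde), and the acid then closes the isopropenyl group onto the free, non-chelated 4-OH by Markovnikov 5-exo-trig hydroalkoxylation, as in the o-methallylphenol route to 2,2-dimethyl-2,3-dihydrobenzofurans; the new C3 stereocentre is racemic and disappears in step 4.

Step 3
Reactants: 6 rac-4-hydroxy-3-(hydroxymethyl)-2,2-dimethyl-2,3-dihydro-1-benzofuran-5-carbaldehyde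
Product: 7 rac-4-(allyloxy)-3-(hydroxymethyl)-2,2-dimethyl-2,3-dihydro-1-benzofuran-5-carbaldehyde
Conditions: allyl bromide, K2CO3, DMF, 40 °C
Reagents that add atoms: allyl bromide, C=CCBr
Why: Williamson O-allylation of the phenoxide should be selective because carbonate does not deprotonate the primary alcohol.

Step 4
Reactants: 7 rac-4-(allyloxy)-3-(hydroxymethyl)-2,2-dimethyl-2,3-dihydro-1-benzofuran-5-carbaldehyde
Product: 9 5-(allyloxy)-2,2-dimethyl-2H-chromene-6-carbaldehyde, via rac-[4-(allyloxy)-5-formyl-2,2-dimethyl-2,3-dihydro-1-benzofuran-3-yl]methyl trifluoromethanesulfonate 8 (not isolated)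
Conditions: Tf2O, 2,6-di-tert-butyl-4-methylpyridine, CH2Cl2, −78 °C to rt
Reagents that add atoms: none
Why: The primary triflate 8 should ionise with participation of the aryl carbon C3a (3-exo-tet closure to a spiro-cyclopropane phenonium ion stabilised by the two ortho oxygens), the old C3–C3a bond then breaks, and loss of a proton from the resulting chromanyl cation (directly or after a 1,2-hydride shift to the benzylic position) gives the C3=C4 alkene. The closest known reaction type is the Wagner–Meerwein (neophyl-type) ring expansion of benzo-fused cycloalkylmethyl sulfonates and halides, as in the indan-1-ylmethyl to dihydronaphthalene and 3-(halomethyl)indoline to tetrahydroquinoline rearrangements. No ring is closed by a tethered nucleophile: the six-membered ring arises from the five-membered one through the 1,2-shift, and no stereocentre is formed, since the racemic C3 centre becomes sp2. The step needs the 1,2-aryl shift to win over a 1,2-hydride shift from C3 and over E2 elimination to the exocyclic alkene; the 2,6-dioxygenated migrating carbon, the hindered non-nucleophilic base and the low temperature should secure this, and a competing shift of C2 would lead to the same chromene. The alkene can only form between C3 and C4 because C2 carries no hydrogen.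

Step 5
Reactants: 9 5-(allyloxy)-2,2-dimethyl-2H-chromene-6-carbaldehyde
Product: 10 2-[5-(allyloxy)-2,2-dimethyl-2H-chromen-6-yl]acetonitrile
Conditions: TosMIC, t-BuOK, DME, −50 °C; then MeOH, reflux
Reagents that add atoms: p-toluenesulfonylmethyl isocyanide (TosMIC), Cc1ccc(cc1)S(=O)(=O)C[N+]#[C-]
Why: the van Leusen reductive cyanation should convert ArCHO into ArCH2CN in one operation under basic conditions that leave the chromene and the allyl ether untouched.

Step 6
Reactants: 10 2-[5-(allyloxy)-2,2-dimethyl-2H-chromen-6-yl]acetonitrile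
Product: 11 2-[5-(allyloxy)-2,2-dimethyl-2H-chromen-6-yl]acetic acid
Conditions: KOH, EtOH/H2O, reflux; then 1 M HCl, 0 °C, to pH 3
Reagents that add atoms: water (as aqueous KOH), O
Why: alkaline nitrile hydrolysis should give the arylacetic acid, and the brief cold acidification is mild enough for the chromene.

Step 7
Reactants: 11 2-[5-(allyloxy)-2,2-dimethyl-2H-chromen-6-yl]acetic acid; 12 (R)-4-benzyl-1,3-oxazolidin-2-one
Product: 14 (R)-3-{2-[5-(allyloxy)-2,2-dimethyl-2H-chromen-6-yl]acetyl}-4-benzyl-1,3-oxazolidin-2-one, via 2-[5-(allyloxy)-2,2-dimethyl-2H-chromen-6-yl]acetic pivalic anhydride 13 (not isolated)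
Conditions: PivCl, Et3N, THF, −20 °C; then 12, LiCl, rt
Reagents that add atoms: none
Why: N-acylation of the Evans auxiliary through the mixed pivalic anhydride should occur at the less hindered arylacetyl carbonyl.

Step 8
Reactants: 1 2,4-dihydroxybenzaldehyde; 15 prenyl bromide (1-bromo-3-methylbut-2-ene)
Product: 16 2,4-dihydroxy-3-(3-methylbut-2-en-1-yl)benzaldehyde
Conditions: KOH (aq), 0 °C to rt
Reagents that add atoms: none
Why: nuclear C-prenylation of the resorcinolate in water should favour C3, the carbon ortho to both phenoxide oxygens, and the C5 and O-alkylated isomers would be removed by chromatography.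

Step 9
Reactants: 16 2,4-dihydroxy-3-(3-methylbut-2-en-1-yl)benzaldehyde
Product: 17 2,4-bis[(tert-butyldimethylsilyl)oxy]-3-(3-methylbut-2-en-1-yl)benzaldehyde
Conditions: TBSOTf, 2,6-lutidine, CH2Cl2, 0 °C
Reagents that add atoms: tert-butyldimethylsilyl triflate, CC(C)(C)[Si](C)(C)OS(=O)(=O)C(F)(F)F
Why: the silyl triflate should silylate both phenols, including the hindered chelated 2-OH.

Step 10
Reactants: 17 2,4-bis[(tert-butyldimethylsilyl)oxy]-3-(3-methylbut-2-en-1-yl)benzaldehyde
Product: 18 {2,4-bis[(tert-butyldimethylsilyl)oxy]-3-(3-methylbut-2-en-1-yl)phenyl}methanol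
Conditions: DIBAL-H, CH2Cl2, −78 °C; Rochelle salt work-up
Reagents that add atoms: none
Why: hydride reduction of the aldehyde at low temperature through an aluminium alkoxide should avoid O-to-O silyl migration.

Step 11
Reactants: 18 {2,4-bis[(tert-butyldimethylsilyl)oxy]-3-(3-methylbut-2-en-1-yl)phenyl}methanol
Product: 19 1-(bromomethyl)-2,4-bis[(tert-butyldimethylsilyl)oxy]-3-(3-methylbut-2-en-1-yl)benzene
Conditions: CBr4, PPh3, CH2Cl2, 0 °C; used at once
Reagents that add atoms: carbon tetrabromide, BrC(Br)(Br)Br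
Why: Appel bromination is neutral and should spare the silyl ethers and the prenyl group.

Step 12
Reactants: 14 (R)-3-{2-[5-(allyloxy)-2,2-dimethyl-2H-chromen-6-yl]acetyl}-4-benzyl-1,3-oxazolidin-2-one; 19 1-(bromomethyl)-2,4-bis[(tert-butyldimethylsilyl)oxy]-3-(3-methylbut-2-en-1-yl)benzene
Product: 21 (R)-3-[(2R)-2-[5-(allyloxy)-2,2-dimethyl-2H-chromen-6-yl]-3-{2,4-bis[(tert-butyldimethylsilyl)oxy]-3-(3-methylbut-2-en-1-yl)phenyl}propanoyl]-4-benzyl-1,3-oxazolidin-2-one, via the sodium (Z)-enolate of 14 20 (not isolated)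
Conditions: NaHMDS (1.0 equiv), THF, −78 °C; then 19, −78 to −40 °C
Reagents that add atoms: none
Why: in this Evans asymmetric alkylation the chelated (Z)-enolate should be attacked by the benzyl bromide on the face opposite the 4-benzyl group, which with the (R)-auxiliary sets the new centre as R (the later C3 of the isoflavan).

Step 13
Reactants: 21 the alkylated imide
Product: 22 (2R)-2-[5-(allyloxy)-2,2-dimethyl-2H-chromen-6-yl]-3-{2,4-bis[(tert-butyldimethylsilyl)oxy]-3-(3-methylbut-2-en-1-yl)phenyl}propan-1-ol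
Conditions: LiBH4, MeOH (1 equiv), THF, 0 °C
Reagents that add atoms: none
Why: reductive cleavage of the imide should give the primary alcohol without epimerising the α-aryl centre and release the auxiliary.

Step 14
Reactants: 22 the bis-silyl alcohol
Product: 23 4-{(2R)-2-[5-(allyloxy)-2,2-dimethyl-2H-chromen-6-yl]-3-hydroxypropyl}-2-(3-methylbut-2-en-1-yl)benzene-1,3-diol
Conditions: TBAF, AcOH, THF, 0 °C
Reagents that add atoms: none
Why: buffered fluoride should cleave both aryl silyl ethers while the allyl ether on the B ring stays in place.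

Step 15
Reactants: 23 the triol
Product: 24 (3R)-3-[5-(allyloxy)-2,2-dimethyl-2H-chromen-6-yl]-8-(3-methylbut-2-en-1-yl)chroman-7-ol
Conditions: PPh3, DIAD, THF (0.01 M), 0 °C to rt
Reagents that add atoms: none
Why: intramolecular Mitsunobu etherification (6-exo-tet) should close the chroman through the A-ring 2-OH, the only free phenol within reach since the B-ring 2′-oxygen is allylated, and the stereocentre is untouched because substitution occurs at CH2.

Step 16
Reactants: 24 the O-allyl isoflavan
Product: 25 (3R)-3-(5-hydroxy-2,2-dimethyl-2H-chromen-6-yl)-8-(3-methylbut-2-en-1-yl)chroman-7-ol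
Conditions: Pd(PPh3)4 (cat.), morpholine, THF, rt
Reagents that add atoms: none
Why: Tsuji–Trost deallylation of the aryl allyl ether is acid-free, so the o-prenylphenol and the chromene should survive.

**Compound list**

1 | 2,4-dihydroxybenzaldehyde | O=Cc1ccc(O)cc1O | starting material
2 | (2E)-4-chloro-3-methylbut-2-en-1-yl acetate | CC(=O)OC/C=C(C)/CCl | starting material
3 | (2E)-4-(4-formyl-3-hydroxyphenoxy)-3-methylbut-2-en-1-yl acetate | O=Cc1ccc(OC/C(C)=C/COC(C)=O)cc1O | intermediate
4 | 2-hydroxy-4-{[(2E)-4-hydroxy-2-methylbut-2-en-1-yl]oxy}benzaldehyde | O=Cc1ccc(OC/C(C)=C/CO)cc1O | intermediate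
5 | rac-2,4-dihydroxy-3-(1-hydroxy-3-methylbut-3-en-2-yl)benzaldehyde | O=Cc1ccc(O)c(C(CO)C(C)=C)c1O | intermediate
6 | rac-4-hydroxy-3-(hydroxymethyl)-2,2-dimethyl-2,3-dihydro-1-benzofuran-5-carbaldehyde | O=Cc1ccc2OC(C)(C)C(CO)c2c1O | intermediate
7 | rac-4-(allyloxy)-3-(hydroxymethyl)-2,2-dimethyl-2,3-dihydro-1-benzofuran-5-carbaldehyde | O=Cc1ccc2OC(C)(C)C(CO)c2c1OCC=C | intermediate
8 | rac-[4-(allyloxy)-5-formyl-2,2-dimethyl-2,3-dihydro-1-benzofuran-3-yl]methyl trifluoromethanesulfonate | O=Cc1ccc2OC(C)(C)C(COS(=O)(=O)C(F)(F)F)c2c1OCC=C | intermediate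
9 | 5-(allyloxy)-2,2-dimethyl-2H-chromene-6-carbaldehyde | O=Cc1ccc2OC(C)(C)C=Cc2c1OCC=C | intermediate
10 | 2-[5-(allyloxy)-2,2-dimethyl-2H-chromen-6-yl]acetonitrile | N#CCc1ccc2OC(C)(C)C=Cc2c1OCC=C | intermediate
11 | 2-[5-(allyloxy)-2,2-dimethyl-2H-chromen-6-yl]acetic acid | OC(=O)Cc1ccc2OC(C)(C)C=Cc2c1OCC=C | intermediate
12 | (R)-4-benzyl-1,3-oxazolidin-2-one | O=C1OC[C@@H](Cc2ccccc2)N1 | starting material
13 | 2-[5-(allyloxy)-2,2-dimethyl-2H-chromen-6-yl]acetic pivalic anhydride | CC(C)(C)C(=O)OC(=O)Cc1ccc2OC(C)(C)C=Cc2c1OCC=C | intermediate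
14 | (R)-3-{2-[5-(allyloxy)-2,2-dimethyl-2H-chromen-6-yl]acetyl}-4-benzyl-1,3-oxazolidin-2-one | O=C1OC[C@@H](Cc2ccccc2)N1C(=O)Cc1ccc2OC(C)(C)C=Cc2c1OCC=C | intermediate
15 | prenyl bromide (1-bromo-3-methylbut-2-ene) | CC(C)=CCBr | starting material
16 | 2,4-dihydroxy-3-(3-methylbut-2-en-1-yl)benzaldehyde | O=Cc1ccc(O)c(CC=C(C)C)c1O | intermediate
17 | 2,4-bis[(tert-butyldimethylsilyl)oxy]-3-(3-methylbut-2-en-1-yl)benzaldehyde | O=Cc1ccc(O[Si](C)(C)C(C)(C)C)c(CC=C(C)C)c1O[Si](C)(C)C(C)(C)C | intermediate
18 | {2,4-bis[(tert-butyldimethylsilyl)oxy]-3-(3-methylbut-2-en-1-yl)phenyl}methanol | OCc1ccc(O[Si](C)(C)C(C)(C)C)c(CC=C(C)C)c1O[Si](C)(C)C(C)(C)C | intermediate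
19 | 1-(bromomethyl)-2,4-bis[(tert-butyldimethylsilyl)oxy]-3-(3-methylbut-2-en-1-yl)benzene | BrCc1ccc(O[Si](C)(C)C(C)(C)C)c(CC=C(C)C)c1O[Si](C)(C)C(C)(C)C | intermediate
20 | sodium (Z)-enolate of 14 | O=C1OC[C@@H](Cc2ccccc2)N1/C([O-])=C/c1ccc2OC(C)(C)C=Cc2c1OCC=C.[Na+] | intermediate
21 | (R)-3-[(2R)-2-[5-(allyloxy)-2,2-dimethyl-2H-chromen-6-yl]-3-{2,4-bis[(tert-butyldimethylsilyl)oxy]-3-(3-methylbut-2-en-1-yl)phenyl}propanoyl]-4-benzyl-1,3-oxazolidin-2-one | O=C1OC[C@@H](Cc2ccccc2)N1C(=O)[C@H](Cc1ccc(O[Si](C)(C)C(C)(C)C)c(CC=C(C)C)c1O[Si](C)(C)C(C)(C)C)c1ccc2OC(C)(C)C=Cc2c1OCC=C | intermediate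
22 | (2R)-2-[5-(allyloxy)-2,2-dimethyl-2H-chromen-6-yl]-3-{2,4-bis[(tert-butyldimethylsilyl)oxy]-3-(3-methylbut-2-en-1-yl)phenyl}propan-1-ol | OC[C@@H](c1ccc2OC(C)(C)C=Cc2c1OCC=C)Cc1ccc(O[Si](C)(C)C(C)(C)C)c(CC=C(C)C)c1O[Si](C)(C)C(C)(C)C | intermediate
23 | 4-{(2R)-2-[5-(allyloxy)-2,2-dimethyl-2H-chromen-6-yl]-3-hydroxypropyl}-2-(3-methylbut-2-en-1-yl)benzene-1,3-diol | OC[C@@H](c1ccc2OC(C)(C)C=Cc2c1OCC=C)Cc1ccc(O)c(CC=C(C)C)c1O | intermediate
24 | (3R)-3-[5-(allyloxy)-2,2-dimethyl-2H-chromen-6-yl]-8-(3-methylbut-2-en-1-yl)chroman-7-ol | CC(C)=CCc1c(O)ccc2c1OC[C@@H](c1ccc3OC(C)(C)C=Cc3c1OCC=C)C2 | intermediate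
25 | (3R)-3-(5-hydroxy-2,2-dimethyl-2H-chromen-6-yl)-8-(3-methylbut-2-en-1-yl)chroman-7-ol | CC(C)=CCc1c(O)ccc2c1OC[C@@H](c1ccc3c(c1O)C=CC(C)(C)O3)C2 | target

**Step count and risks**

Total step count: 16. Longest linear sequence: 12 steps (steps 1–7 and 12–16).

The three steps most likely to fail:

1. Step 4. The ionisation may follow a 1,2-hydride shift from C3 or an E2 path to the exocyclic alkene instead of the aryl shift, and the electron-rich chromene may oligomerise under cationic conditions. The fallback sets out from 7 and comes back at 9, and keeps the ring enlargement but moves it to a radical manifold. Alcohol 7 would be converted (I2, PPh3, imidazole) into the iodide rac-4-(allyloxy)-3-(iodomethyl)-2,2-dimethyl-2,3-dihydro-1-benzofuran-5-carbaldehyde F1. Slow addition of (Me3Si)3SiH/AIBN in toluene at 100 °C should let the primary radical undergo the neophyl-type 1,2-aryl migration before reduction, giving the ring-expanded chroman 5-(allyloxy)-2,2-dimethylchromane-6-carbaldehyde F2. DDQ dehydrogenation in dioxane would then return chromene 9.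

2. Step 2. The allyl unit may migrate to C5 or follow the abnormal Claisen pathway at 180 °C, and under reversible acid conditions ring closure may occur through the chelated 2-OH. The fallback sets out from 4 and comes back at 6. The thermal stage would be run alone and 5 isolated. A kinetic, base-mediated iodoetherification (I2, NaHCO3, MeCN, 0 °C) through the more acidic 4-phenoxide should then give 4-hydroxy-3-(hydroxymethyl)-2-(iodomethyl)-2-methyl-2,3-dihydro-1-benzofuran-5-carbaldehyde F3 as a diastereomer mixture. Radical deiodination ((Me3Si)3SiH, AIBN) would convert the iodomethyl group into the second methyl group and give 6.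

3. Step 8. Alkylation of the ambident resorcinolate may be poorly selective between C3, C5 and oxygen, and may over-alkylate. The fallback sets out from 1 and comes back at 16. Alkylation of 1 with 3-chloro-3-methylbut-1-yne (K2CO3, KI, CuI, acetone) should give 2-hydroxy-4-[(2-methylbut-3-yn-2-yl)oxy]benzaldehyde F4. Lindlar semi-hydrogenation would give 2-hydroxy-4-[(2-methylbut-3-en-2-yl)oxy]benzaldehyde F5. A chelation-controlled Claisen rearrangement (N,N-diethylaniline, 130 °C) should then deliver the prenyl group to C3 and give 16.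

**Further compounds**

F1 | step 4 | rac-4-(allyloxy)-3-(iodomethyl)-2,2-dimethyl-2,3-dihydro-1-benzofuran-5-carbaldehyde | O=Cc1ccc2OC(C)(C)C(CI)c2c1OCC=C
F2 | step 4 | 5-(allyloxy)-2,2-dimethylchromane-6-carbaldehyde | O=Cc1ccc2OC(C)(C)CCc2c1OCC=C
F3 | step 2 | 4-hydroxy-3-(hydroxymethyl)-2-(iodomethyl)-2-methyl-2,3-dihydro-1-benzofuran-5-carbaldehyde (diastereomer mixture) | O=Cc1ccc2OC(C)(CI)C(CO)c2c1O
F4 | step 8 | 2-hydroxy-4-[(2-methylbut-3-yn-2-yl)oxy]benzaldehyde | O=Cc1ccc(OC(C)(C)C#C)cc1O
F5 | step 8 | 2-hydroxy-4-[(2-methylbut-3-en-2-yl)oxy]benzaldehyde | O=Cc1ccc(OC(C)(C)C=C)cc1O
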